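(The runs are calculated for substances that don't exist; the scatter is artificial.)

| flask | starting material | protic impurity | remark | time |
|---|---|---|---|---|
| south-west | 0.20 M | 0.044 M | run made earlier |  |
| west | 0.20 M | 0.090 M | run made earlier |  |
| south | 0.20 M | 0.24 M | run made earlier |  |
| north-west | 0.23 M | 0.10 M | run made earlier |  |
| noon | 0.20 M | 0.100 M |  | 10 h |
| dawn | 0.10 M | 0.0500 M |  | 10 h |
| dusk | 0.050 M | 0.150 M |  | 10 h |
| spring | 0.060 M | 0.200 M |  | 10 h |
| midnight | 0.80 M | 0.200 M |  | 10 h |

| run | time / h | single ring / % | starting material / % |
|---|---|---|---|
| south-west | 2.00 | 20.5 | 1.4 |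
| south-west | 4.00 | 22.3 | 0 |
| south-west | 5.00 | 22.5 | 0.3 |
| south-west | 8.00 | 22.9 | 0.8 |
| west | 2.00 | 21.1 | 1.7 |
| west | 4.00 | 22.7 | 0.7 |
| west | 5.00 | 22.3 | 0 |
| west | 8.00 | 22.3 | 0 |
| south | 2.00 | 21.0 | 2.2 |
| south | 4.00 | 21.8 | 0.6 |
| south | 5.00 | 21.6 | 0 |
| south | 8.00 | 22.5 | 0.1 |
| north-west | 0.500 | 13.3 | 12.1 |
| north-west | 1.33 | 18.1 | 2.2 |
| north-west | 3.00 | 20.2 | 0.8 |
| north-west | 8.00 | 20.0 | 0 |

(each reading ± 0.5 percentage points)

- a reading or a percentage of single ring counts all its forms, free or not
- a reading of starting material is of its free form alone

1. ranking by amount of single ring, in percent of the starting material charged, from high to low, at 10 h (noon / dawn / dusk / spring / midnight)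
2. the same order at 2.0 h (noon / dawn / dusk / spring / midnight)
3. the amount of single ring, in percent of the starting material charged of the flask you put first, at 10 h
4. the amount of single ring, in percent of the starting material charged of the flask you put last, at 10 h

- The easy step is to read the plateau: the south-west, west and south runs share one charge of starting material, and their last readings of single ring average 22.6 % while protic impurity rises 5.45-fold, so we freeze the impurity and leave it out of our reckoning.
- The north-west run, with a larger charge, reads 20.0 %, so we let two paths compete for starting material: closure, first order, and a path second order in it.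
- If a fraction a of the charge remains, single ring takes one part in (one plus r·a) of what is consumed, and averaging that share over the run gives the logarithm of (one plus r), divided by r.
- Solving this against the plateau gives r = 11.0 for the 0.20 M charge; this is the crowding number, a selectivity factor: the rate of the second-order path over that of closure at full charge.
- Dusk holds a quarter of that charge, so its crowding number is 2.75.
- The share curves upward as a falls, so its average lies above the share at half conversion, which gives a lower bound of 42.1 % for dusk.
- The same curve keeps the average below the mean of the two end shares, which gives an upper bound of 63.3 % for dusk.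
- Tightened to the exact average, we commit to 48.0 % for dusk and, with r = 44.0, to 8.64 % for midnight.
- Crowding rises with charge, so we rank the flasks by charge, smallest first, at both times; the south-west run already reads 20.5 % at 2.00 h against 22.9 % at 8.00 h.
- The forecast gives dusk > spring > dawn > noon > midnight at 10 h and dusk > spring > dawn > noon > midnight at 2.0 h, with 47.7 % and 8.5 %, from “first-order ring closure competing with second-order oligomerisation”; its top is 0.30 percentage points below ours, and within the bracket.
- The flasks give dusk > spring > dawn > noon > midnight at 10 h and dusk > spring > dawn > noon > midnight at 2.0 h, with dusk at 46.7 %, inside the bracket, and midnight at 8.05 %.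

    starting material → single ring (k = 2.27 × 10⁻⁴ s⁻¹)
    2 starting material → open dimer (k = 0.00584 M⁻¹ s⁻¹)
    starting material + open dimer → open trimer (k = 6.14 × 10⁻⁴ M⁻¹ s⁻¹)
    open dimer → ring dimer (k = 2.69 × 10⁻⁵ s⁻¹)
    starting material + single ring ⇌ idle adduct, settled at all times (K = 5.50 M⁻¹)
    starting material + protic impurity → quenched substrate (k = 1.81 × 10⁻⁴ M⁻¹ s⁻¹)

- Just after the start of dusk, closure uses starting material at 0.39 of the rate of the step to open dimer, against 0.364 from the crowding number, and at 0.498 h that ratio stands at 1.2. Single ring in dusk has moved 5 points from its own value once protic impurity reaches 0.442 M. A neighbour of dusk with 12.0 equiv of protic impurity has the same crowding number, 2.75, which still says 48.0 %, but at 10.0 h it holds 39.4 % single ring and 18.7 % quenched substrate.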